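**Strategy.** Numbering follows 1-benzoxepine (O1, C2–C5, C5a, C6–C9, C9a). The route rests on cutting C4–C5 and C5a–C9a: the C5–C5a unit, wedged between the fully substituted C9a and the C4 carbinol, is a latent vinyl group acting as a vicinal dianion. A zirconocene-mediated bicyclization of an acyclic 1,7-enyne closes the cyclohexane at C5a–C9a through a zirconacyclopentene (a ring absent from the target). Its Zr–C5 bond then inserts an enantiopure enal, forging C4–C5 and uniting both halves. C9a emerges as an exocyclic alkene, which later accepts the C2 hydroxyl by alkoxymercuration to close the oxepane with the axial C9a methyl.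

Key step: step 6

Remark on the chemistry: 2-bromo-3,3-diethoxyprop-1-ene (6) and 2-bromo-N-methoxy-N-methylacetamide (7) are taken as catalogue chemicals. Position labels C2–C9a in intermediates refer to the atoms they become in the target.

Step 1
Reactants: 1 5-(trimethylsilyl)pent-4-yn-1-ol; 2 3-methylbuta-1,2-diene
Product: 4 (S)-3,3-dimethyl-8-(trimethylsilyl)oct-1-en-7-yn-4-ol, via 5-(trimethylsilyl)pent-4-ynal 3 (not isolated)
Conditions: cyclometalated iridium C,O-benzoate catalyst from [Ir(cod)Cl]2, SEGPHOS (antipode chosen for the S alcohol), 4-cyano-3-nitrobenzoic acid and allyl acetate (5 mol%), Cs2CO3 (cat.), toluene, 50 °C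
Reagents that add atoms: none
Why: Iridium-catalysed hydrogen auto-transfer reverse prenylation (Krische tert-prenylation): 1 is dehydrogenated to 3, the borrowed hydride turns 2 into a 1,1-dimethylallyl–iridium species, and its addition through a closed chair transition state under ligand control sets the future C7 as S next to the new quaternary carbon.

Step 2
Reactants: 4 (S)-3,3-dimethyl-8-(trimethylsilyl)oct-1-en-7-yn-4-ol
Product: 5 (S)-triethyl{[3,3-dimethyl-8-(trimethylsilyl)oct-1-en-7-yn-4-yl]oxy}silane
Conditions: TESOTf, 2,6-lutidine, CH2Cl2, −78 to 0 °C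
Reagents that add atoms: triethylsilyl trifluoromethanesulfonate CC[Si](CC)(CC)OS(=O)(=O)C(F)(F)F
Why: Silylation of the hindered neopentylic alcohol with a silyl triflate removes the acidic proton before the zirconocene step and provides the control element for C5a.

Step 3
Reactants: 6 2-bromo-3,3-diethoxyprop-1-ene; 7 2-bromo-N-methoxy-N-methylacetamide
Product: 9 1-bromo-3-(diethoxymethyl)but-3-en-2-one, via 2-lithio-3,3-diethoxyprop-1-ene 8 (not isolated)
Conditions: t-BuLi (2 equiv), Et2O, −78 °C; then 7, −78 °C; aq. NH4Cl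
Reagents that add atoms: none
Why: Bromine–lithium exchange gives the α-lithioacrolein acetal 8, and its acylation by the Weinreb amide stops at the ketone (Weinreb ketone synthesis), the low temperature sparing the α-bromide.

Step 4
Reactants: 9 1-bromo-3-(diethoxymethyl)but-3-en-2-one
Product: 10 (R)-1-bromo-3-(diethoxymethyl)but-3-en-2-ol
Conditions: (R)-2-methyl-CBS-oxazaborolidine (20 mol%), catecholborane, toluene, −78 °C
Reagents that add atoms: none
Why: Corey–Bakshi–Shibata reduction: with the branched alkenyl group as the large and CH2Br as the small substituent, the R catalyst should give the (R)-bromohydrin (C2 of the target), and catecholborane avoids hydroboration and conjugate reduction.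

Step 5
Reactants: 10 (R)-1-bromo-3-(diethoxymethyl)but-3-en-2-ol
Product: 13 (R)-2-[2-bromo-1-(triethylsilyloxy)ethyl]prop-2-enal, via TES ether acetal 11 (not isolated), via collidinium triflate 12 (not isolated)
Conditions: TESOTf (3 equiv), 2,4,6-collidine, CH2Cl2, 0 °C; then H2O
Reagents that add atoms: triethylsilyl trifluoromethanesulfonate CC[Si](CC)(CC)OS(=O)(=O)C(F)(F)F; water O
Why: O-silylation followed in the same flask by silyl triflate/collidine acetal cleavage (Fujioka conditions): the triflate ionises 11, collidine traps the oxocarbenium ion as 12, and water releases the aldehyde without touching the silyl ether or C2.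

Step 6
Reactants: 5 (S)-triethyl{[3,3-dimethyl-8-(trimethylsilyl)oct-1-en-7-yn-4-yl]oxy}silane; 13 (R)-2-[2-bromo-1-(triethylsilyloxy)ethyl]prop-2-enal
Product: 16 (2RS,4R)-5-bromo-1-[(1S,3S,6E)-2,2-dimethyl-3-(triethylsilyloxy)-6-(trimethylsilylmethylidene)cyclohexyl]-3-methylidene-4-(triethylsilyloxy)pentan-2-ol, via zirconacyclopentene 14 (not isolated), via oxazirconacycle 15 (not isolated)
Conditions: Cp2ZrCl2, n-BuLi (2 equiv), THF, −78 °C; then 5, −78 °C to rt; then 13, 0 °C to rt; sat. aq. NH4Cl
Reagents that add atoms: none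
Why: Cp2ZrBu2 loses butane to give Cp2Zr(1-butene), a divalent zirconocene equivalent that binds the silylalkyne of 5 and cyclises oxidatively with the tethered vinyl group to form C5a–C9a and 14; aldehyde 13 then inserts into the Zr–C5 bond by 1,2-addition to give 15 and the C4–C5 bond, and protonolysis releases 16. The closest known reaction type is the Negishi zirconocene enyne bicyclization with aldehyde insertion into the alkyl–zirconium bond of a zirconacyclopentene. The cyclohexane closes exo with respect to both π bonds (1,7-enyne to a methylidenecyclohexane), the zirconacycle serving as a temporary five-membered ring. C5a is set under reversible cyclisation by the C7 silyl ether, which lies equatorial together with the C5a–C5 bond in the chair-like zirconabicycle; C4 forms without control and is corrected in steps 7 and 8. The step needs insertion at the alkyl rather than the alkenyl Zr–C bond, which the bulky α-silyl group on the alkenyl carbon should secure, and 1,2- rather than 1,4-addition to the enal, the normal mode for oxophilic tetravalent zirconium alkyls.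

Step 7
Reactants: 16 (C4 epimer mixture)
Product: 17 (4R)-5-bromo-1-[(1S,3S,6E)-2,2-dimethyl-3-(triethylsilyloxy)-6-(trimethylsilylmethylidene)cyclohexyl]-3-methylidene-4-(triethylsilyloxy)pentan-2-one
Conditions: Dess–Martin periodinane, NaHCO3, CH2Cl2, 0 °C to rt
Reagents that add atoms: none
Why: Dess–Martin oxidation of the allylic alcohol under buffered conditions converges both C4 epimers into one enone and leaves the silyl ethers, vinylsilane and bromide untouched; any minor C5a epimer is removed here.

Step 8
Reactants: 17 (the enone)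
Product: 18 (2R,4R)-5-bromo-1-[(1S,3S,6E)-2,2-dimethyl-3-(triethylsilyloxy)-6-(trimethylsilylmethylidene)cyclohexyl]-3-methylidene-4-(triethylsilyloxy)pentan-2-ol
Conditions: (S)-2-methyl-CBS-oxazaborolidine, catecholborane, toluene, −78 °C
Reagents that add atoms: none
Why: Corey–Bakshi–Shibata reduction of the α-methylidene ketone: the alkenyl group acts as the large substituent, so the S catalyst should give the (R)-carbinol at C4 under reagent control.

Step 9
Reactants: 18 (the C4 alcohol)
Product: 19 (2R,4R)-5-bromo-1-[(1S,3S,6E)-2,2-dimethyl-3-(triethylsilyloxy)-6-(trimethylsilylmethylidene)cyclohexyl]-3-methylidene-4-(triethylsilyloxy)pentan-2-yl benzoate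
Conditions: BzCl, pyridine, DMAP (cat.), CH2Cl2, 0 °C to rt
Reagents that add atoms: benzoyl chloride O=C(Cl)c1ccccc1
Why: DMAP-catalysed acylation blocks the C4 oxygen, which would otherwise outcompete the C2 hydroxyl in step 11 by five-membered ring closure; the benzoate tolerates acid, hydride at −78 °C and Appel conditions.

Step 10
Reactants: 19 (the benzoate)
Product: 20 (2R,4R)-5-bromo-4-hydroxy-1-[(1R,3S)-3-hydroxy-2,2-dimethyl-6-methylidenecyclohexyl]-3-methylidenepentan-2-yl benzoate
Conditions: CF3CO2H, CH2Cl2, H2O (trace), 0 °C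
Reagents that add atoms: none
Why: Acidolysis: protodesilylation of the vinylsilane by ipso protonation through the tertiary β-silyl cation (much faster than protonation of the resulting 1,1-disubstituted alkene) and cleavage of both TES ethers, while benzoate and bromide are acid-stable.

Step 11
Reactants: 20 (the diol with exocyclic alkene)
Product: 22 (2R,4R,5aS,7S,9aS)-2-(bromomethyl)-7-hydroxy-6,6,9a-trimethyl-3-methylidenedecahydro-1-benzoxepin-4-yl benzoate, via alkylmercury trifluoroacetate 21 (not isolated)
Conditions: Hg(O2CCF3)2, CH2Cl2, −20 to 0 °C; then NaBH4, aq. NaOH, 0 °C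
Reagents that add atoms: none
Why: Intramolecular alkoxymercuration–reductive demercuration: divalent mercury activates the electron-rich exocyclic alkene, and the C2 hydroxyl adds to tertiary C9a (Markovnikov, 7-exo) from the equatorial direction because the axial approach is blocked by the axial C6 methyl, so the oxepane is trans-fused with the new methyl axial (C9a S).

Step 12
Reactants: 22 (the C7 alcohol)
Product: 23 (2R,4R,5aS,9aS)-2-(bromomethyl)-6,6,9a-trimethyl-3-methylidene-7-oxodecahydro-1-benzoxepin-4-yl benzoate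
Conditions: Dess–Martin periodinane, NaHCO3, CH2Cl2, rt
Reagents that add atoms: none
Why: Dess–Martin oxidation of the only free hydroxyl gives the C7 ketone and erases the relay stereocentre.

Step 13
Reactants: 23 (the C7 ketone)
Product: 24 (2R,4R,5aS,7R,9aS)-2-(bromomethyl)-7-hydroxy-6,6,9a-trimethyl-3-methylidenedecahydro-1-benzoxepin-4-yl benzoate
Conditions: LiBH(s-Bu)3 (L-selectride), THF, −78 °C; aq. NH4Cl
Reagents that add atoms: none
Why: The bulky trialkylborohydride attacks the ketone flanked by the gem-dimethyl carbon from the equatorial direction and should give the axial (7R) alcohol, as is usual for 4,4-dimethyl-3-keto terpenoids.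

Step 14
Reactants: 24 (the axial C7 alcohol)
Product: 25 (2R,4R,5aS,7S,9aS)-7-bromo-2-(bromomethyl)-6,6,9a-trimethyl-3-methylidenedecahydro-1-benzoxepin-4-yl benzoate
Conditions: CBr4, PPh3, toluene, 0 to 60 °C
Reagents that add atoms: carbon tetrabromide BrC(Br)(Br)Br
Why: Appel reaction: SN2 displacement of the phosphorus-activated axial oxygen by bromide with inversion should give the equatorial (7S) bromide.

Step 15
Reactants: 25 (the bromo benzoate)
Product: 26 (2R,4R,5aS,7S,9aS)-7-bromo-2-(bromomethyl)-6,6,9a-trimethyl-3-methylidenedecahydro-1-benzoxepin-4-ol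
Conditions: i-Bu2AlH, CH2Cl2, −78 °C; Rochelle salt
Reagents that add atoms: none
Why: Reductive ester cleavage at −78 °C frees the C4 alcohol without a warm free alkoxide that could displace the neighbouring primary bromide.

**Compound list**

1 | 5-(trimethylsilyl)pent-4-yn-1-ol | C[Si](C)(C)C#CCCCO | starting material
2 | 3-methylbuta-1,2-diene | CC(C)=C=C | starting material
3 | 5-(trimethylsilyl)pent-4-ynal | C[Si](C)(C)C#CCCC=O | intermediate
4 | (S)-3,3-dimethyl-8-(trimethylsilyl)oct-1-en-7-yn-4-ol | C=CC(C)(C)[C@@H](O)CCC#C[Si](C)(C)C | intermediate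
5 | (S)-triethyl{[3,3-dimethyl-8-(trimethylsilyl)oct-1-en-7-yn-4-yl]oxy}silane | C=CC(C)(C)[C@@H](O[Si](CC)(CC)CC)CCC#C[Si](C)(C)C | intermediate
6 | 2-bromo-3,3-diethoxyprop-1-ene | C=C(Br)C(OCC)OCC | starting material
7 | 2-bromo-N-methoxy-N-methylacetamide | CON(C)C(=O)CBr | starting material
8 | 2-lithio-3,3-diethoxyprop-1-ene | [Li]C(=C)C(OCC)OCC | intermediate
9 | 1-bromo-3-(diethoxymethyl)but-3-en-2-one | C=C(C(OCC)OCC)C(=O)CBr | intermediate
10 | (R)-1-bromo-3-(diethoxymethyl)but-3-en-2-ol | C=C(C(OCC)OCC)[C@@H](O)CBr | intermediate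
11 | (R)-{[1-bromo-3-(diethoxymethyl)but-3-en-2-yl]oxy}triethylsilane | C=C(C(OCC)OCC)[C@@H](O[Si](CC)(CC)CC)CBr | intermediate
12 | 1-{(3R)-4-bromo-1-ethoxy-2-methylidene-3-(triethylsilyloxy)butyl}-2,4,6-trimethylpyridinium triflate | C=C(C(OCC)[n+]1c(C)cc(C)cc1C)[C@@H](O[Si](CC)(CC)CC)CBr.[O-]S(=O)(=O)C(F)(F)F | intermediate
13 | (R)-2-[2-bromo-1-(triethylsilyloxy)ethyl]prop-2-enal | C=C(C=O)[C@@H](O[Si](CC)(CC)CC)CBr | intermediate
14 | zirconacyclopentene: Cp2Zr bridging the silylated alkenyl carbon and C5 of the cyclised enyne (5aS,7S) | C[Si](C)(C)C1=C2CC[C@H](O[Si](CC)(CC)CC)C(C)(C)[C@@H]2C[Zr]1(C3C=CC=C3)C3C=CC=C3 | intermediate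
15 | seven-membered oxazirconacycle from insertion of 13 into the Zr–C5 bond of 14 | C[Si](C)(C)C1=C2CC[C@H](O[Si](CC)(CC)CC)C(C)(C)[C@@H]2CC(C(=C)[C@@H](O[Si](CC)(CC)CC)CBr)O[Zr]1(C3C=CC=C3)C3C=CC=C3 | intermediate
16 | (2RS,4R)-5-bromo-1-[(1S,3S,6E)-2,2-dimethyl-3-(triethylsilyloxy)-6-(trimethylsilylmethylidene)cyclohexyl]-3-methylidene-4-(triethylsilyloxy)pentan-2-ol | C[Si](C)(C)/C=C1\CC[C@H](O[Si](CC)(CC)CC)C(C)(C)[C@@H]1CC(O)C(=C)[C@@H](O[Si](CC)(CC)CC)CBr | intermediate
17 | (4R)-5-bromo-1-[(1S,3S,6E)-2,2-dimethyl-3-(triethylsilyloxy)-6-(trimethylsilylmethylidene)cyclohexyl]-3-methylidene-4-(triethylsilyloxy)pentan-2-one | C[Si](C)(C)/C=C1\CC[C@H](O[Si](CC)(CC)CC)C(C)(C)[C@@H]1CC(=O)C(=C)[C@@H](O[Si](CC)(CC)CC)CBr | intermediate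
18 | (2R,4R)-alcohol from 17 | C[Si](C)(C)/C=C1\CC[C@H](O[Si](CC)(CC)CC)C(C)(C)[C@@H]1C[C@@H](O)C(=C)[C@@H](O[Si](CC)(CC)CC)CBr | intermediate
19 | benzoate of 18 | C[Si](C)(C)/C=C1\CC[C@H](O[Si](CC)(CC)CC)C(C)(C)[C@@H]1C[C@@H](OC(=O)c2ccccc2)C(=C)[C@@H](O[Si](CC)(CC)CC)CBr | intermediate
20 | (2R,4R)-5-bromo-4-hydroxy-1-[(1R,3S)-3-hydroxy-2,2-dimethyl-6-methylidenecyclohexyl]-3-methylidenepentan-2-yl benzoate | C=C1CC[C@H](O)C(C)(C)[C@@H]1C[C@@H](OC(=O)c2ccccc2)C(=C)[C@@H](O)CBr | intermediate
21 | oxepane 22 carrying CH2HgO2CCF3 in place of the C9a methyl | C=C1[C@H](OC(=O)c3ccccc3)C[C@H]2C(C)(C)[C@@H](O)CC[C@]2(C[Hg]OC(=O)C(F)(F)F)O[C@H]1CBr | intermediate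
22 | (2R,4R,5aS,7S,9aS)-2-(bromomethyl)-7-hydroxy-6,6,9a-trimethyl-3-methylidenedecahydro-1-benzoxepin-4-yl benzoate | C=C1[C@H](OC(=O)c3ccccc3)C[C@H]2C(C)(C)[C@@H](O)CC[C@]2(C)O[C@H]1CBr | intermediate
23 | (2R,4R,5aS,9aS)-2-(bromomethyl)-6,6,9a-trimethyl-3-methylidene-7-oxodecahydro-1-benzoxepin-4-yl benzoate | C=C1[C@H](OC(=O)c3ccccc3)C[C@H]2C(C)(C)C(=O)CC[C@]2(C)O[C@H]1CBr | intermediate
24 | (2R,4R,5aS,7R,9aS)-2-(bromomethyl)-7-hydroxy-6,6,9a-trimethyl-3-methylidenedecahydro-1-benzoxepin-4-yl benzoate | C=C1[C@H](OC(=O)c3ccccc3)C[C@H]2C(C)(C)[C@H](O)CC[C@]2(C)O[C@H]1CBr | intermediate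
25 | (2R,4R,5aS,7S,9aS)-7-bromo-2-(bromomethyl)-6,6,9a-trimethyl-3-methylidenedecahydro-1-benzoxepin-4-yl benzoate | C=C1[C@H](OC(=O)c3ccccc3)C[C@H]2C(C)(C)[C@@H](Br)CC[C@]2(C)O[C@H]1CBr | intermediate
26 | (2R,4R,5aS,7S,9aS)-7-bromo-2-(bromomethyl)-6,6,9a-trimethyl-3-methylidenedecahydro-1-benzoxepin-4-ol | C=C1[C@H](O)C[C@H]2C(C)(C)[C@@H](Br)CC[C@]2(C)O[C@H]1CBr | target

**Count.** Total: 15 steps. Longest linear sequence: 13 steps (steps 3–15, from 6 and 7).

**Steps most likely to fail**

Step 6. The enal may insert incompletely or unselectively into the alkyl–zirconium bond (conjugate addition, oligomerisation of the enal). Facial control at C5a by the remote C7 silyl ether may also be only moderate, because its equatorial preference next to the gem-dimethyl carbon is small. The fallback sets out from 5 and separates the two bond formations. Zirconacycle 14 is generated as before but treated with one equivalent of iodine at −78 °C and then aqueous acid, which should cleave the alkyl–zirconium bond and give triethyl{[(1S,3S,4E)-3-(iodomethyl)-2,2-dimethyl-4-(trimethylsilylmethylidene)cyclohexyl]oxy}silane F1. Iodine–lithium exchange (t-BuLi, Et2O–pentane, −78 °C) gives the primary alkyllithium F2, whose 1,2-addition to 13 returns the route at 16.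

Step 11. Capture of the mercurinium ion by trifluoroacetate, or proton loss to endocyclic alkenes, may outrun the entropically slow seven-membered ring closure. The fallback sets out from 20 and uses hydrogen-atom-transfer hydroalkoxylation (Co(salen) catalyst, N-fluoro-2,4,6-trimethylpyridinium tetrafluoroborate, PhSiH3). This generates the tertiary C9a radical and then cation under non-acidic conditions for capture by the C2 hydroxyl, and comes back at 22 without a new compound.

Step 14. Anti-periplanar elimination of the activated axial oxygen and Wagner–Meerwein shift at the neopentylic centre may compete with backside attack by bromide. The fallback sets out from 24 and separates activation from displacement. Tf2O and pyridine in CH2Cl2 at −20 °C give (2R,4R,5aS,7R,9aS)-2-(bromomethyl)-6,6,9a-trimethyl-3-methylidene-7-(trifluoromethylsulfonyloxy)decahydro-1-benzoxepin-4-yl benzoate F3. Displacement with LiBr in acetone–DMPU at room temperature inverts C7 and returns the route at 25.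

**Further compounds**

F1 | step 6 | triethyl{[(1S,3S,4E)-3-(iodomethyl)-2,2-dimethyl-4-(trimethylsilylmethylidene)cyclohexyl]oxy}silane | C[Si](C)(C)/C=C1\CC[C@H](O[Si](CC)(CC)CC)C(C)(C)[C@@H]1CI
F2 | step 6 | primary alkyllithium from F1 | C[Si](C)(C)/C=C1\CC[C@H](O[Si](CC)(CC)CC)C(C)(C)[C@@H]1C[Li]
F0 | step 11 | none | none
F3 | step 14 | (2R,4R,5aS,7R,9aS)-2-(bromomethyl)-6,6,9a-trimethyl-3-methylidene-7-(trifluoromethylsulfonyloxy)decahydro-1-benzoxepin-4-yl benzoate | C=C1[C@H](OC(=O)c3ccccc3)C[C@H]2C(C)(C)[C@H](OS(=O)(=O)C(F)(F)F)CC[C@]2(C)O[C@H]1CBr
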